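**Plan**

Numbering: C1 = tertiary carbinol carrying C7H2OBz, C2 and C3 = acetoxy carbons, C4=C5 = ring alkene, C6 = free secondary carbinol. In the target, C7 and O3 lie on the top face and O1, O2 and O6 on the bottom face.
Cuts: first the acyl–oxygen bonds at O2 and O3 and the C7–OBz bond. Then C7–O1 and C1–C7 of a C1 spiro-oxirane, back to a C1 ketone and a CH2 ylide. Finally C3–O/C6–O and C1–O/C2–O, back to a bis-oxirane and a dibromodiol made from p-benzoquinone.
Enabling feature: without C7 the six-membered ring is a ketone of the all-trans cyclohex-5-ene-1,2,3,4-tetrol. Its twofold axis through the midpoints of C1–C2 and C4=C5 makes C1/C2 and C3/C6 pairwise identical, so one silylation and one oxidation single out C1, and O2 and O6 then flank the carbonyl on the same face.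
Forward: the carbocycle is that of the quinone. Oxiranes C1–C6 and C2–C3 are closed (step 4) and opened (step 5). The spiro-oxirane C1–C7–O is closed (step 8) and opened at C7 by benzoate (step 9). A temporary C1/C6 dioxolane (steps 11–14) lets O2 and O3 be acetylated alone.
Stereochemistry: the absolute configuration comes from a lipase resolution (step 3). C2 is set by inversion at a C–Br carbon, C3 and C6 by inversion in the oxirane opening, and C1 by substrate-controlled delivery of CH2 to the face opposite O2 and O6.

Key step: step 8

Assumption: the lipase follows the usual size rule for secondary alcohols (CHBr large, CH= medium) and acylates the (R)-carbinols faster; the racemic products of steps 1 and 2 are drawn as the enantiomer carried on, and C-labels always follow the target numbering.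

**Step 1**
Reactants: 1 p-benzoquinone
Product: 2 (±)-trans-5,6-dibromocyclohex-2-ene-1,4-dione
Conditions: Br2 (1.0 equiv), CHCl3, 0 °C
Reagents that add atoms: bromine, BrBr
Why: Electrophilic anti addition of bromine through a bromonium ion should stop after one C=C bond because the remaining ene-dione alkene is deactivated, and it sets the trans relation of the future C1 and C2 in racemic form.

**Step 2**
Reactants: 2 (±)-trans-5,6-dibromocyclohex-2-ene-1,4-dione
Product: 3 (±)-(1R*,4R*,5S*,6S*)-5,6-dibromocyclohex-2-ene-1,4-diol (all-trans)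
Conditions: NaBH4, Et2O/H2O, 0 °C
Reagents that add atoms: none
Why: Borohydride 1,2-reduction of both carbonyls with axial hydride delivery to the diequatorial dibromide should leave each new hydroxyl equatorial and trans to the neighbouring bromine, giving the C2-symmetric all-trans diol.

**Step 3**
Reactants: 3 (±)-all-trans dibromodiol
Product: 4 (1R,4R,5S,6S)-5,6-dibromocyclohex-2-ene-1,4-diyl diacetate
Conditions: immobilised Burkholderia cepacia lipase, vinyl acetate, MTBE, 35 °C, stopped near half conversion; chromatography, recrystallisation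
Reagents that add atoms: vinyl acetate, C=COC(C)=O
Why: In this lipase-catalysed kinetic resolution by irreversible transesterification the (R)-carbinols should be acylated faster, and because the diacetate must pass two such selective acylations its enantiopurity is amplified, which fixes the absolute configuration of the whole route.

**Step 4**
Reactants: 4 (1R,4R,5S,6S)-dibromo diacetate
Product: 6 (1R,2R,4R,7R)-3,8-dioxatricyclo[5.1.0.0(2,4)]oct-5-ene (anti-benzene dioxide), via disodium dibromodiolate 5 (not isolated)
Conditions: NaOMe (2.1 equiv), THF/MeOH, 0 °C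
Reagents that add atoms: none
Why: Zemplén-type methanolysis releases the two alkoxides, each of which after ring inversion displaces the antiperiplanar vicinal bromide in an intramolecular Williamson reaction (3-exo-tet) with inversion at C2 and C1, placing the oxirane C2–C3 on the bottom face and the oxirane C1–C6 on the top face.

**Step 5**
Reactants: 6 anti-benzene dioxide
Product: 7 (1S,2S,3S,6S)-3,6-bis(2-naphthylmethoxy)cyclohex-4-ene-1,2-diol (all-trans)
Conditions: 2-naphthylmethanol (8 equiv), BF3·OEt2 (10 mol %), CH2Cl2, −30 → 0 °C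
Reagents that add atoms: 2-naphthylmethanol, OCc1ccc2ccccc2c1
Why: In this Lewis-acid-catalysed alcoholysis of vinyl oxiranes each activated ring should be attacked at its allylic carbon (C3 from the top, C6 from the bottom) in an SN2-like opening with inversion, which sets C3 and C6 trans to the retained inner oxygens and leaves only the two inner hydroxyls free.

**Step 6**
Reactants: 7 C2-symmetric inner diol
Product: 8 (1R,2S,3S,6S)-2-(tert-butyldimethylsilyloxy)-3,6-bis(2-naphthylmethoxy)cyclohex-4-en-1-ol
Conditions: TBSCl (1.1 equiv), imidazole, DMF, rt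
Reagents that add atoms: tert-butyldimethylsilyl chloride, CC(C)(C)[Si](C)(C)Cl
Why: In this imidazole-promoted monosilylation the two hydroxyls are homotopic so either gives the same product, the first silyl group shields its neighbour against a second silylation, and a 1,2-silyl shift would only regenerate the same compound.

**Step 7**
Reactants: 8 mono-TBS alcohol
Product: 9 (2R,3S,6S)-2-(tert-butyldimethylsilyloxy)-3,6-bis(2-naphthylmethoxy)cyclohex-4-en-1-one (C1 ketone)
Conditions: Dess–Martin periodinane, CH2Cl2, 0 °C → rt
Reagents that add atoms: none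
Why: The Dess–Martin oxidation converts the remaining carbinol into the C1 ketone under neutral conditions that should neither move C4=C5 into conjugation nor epimerise C2 or C6.

**Step 8**
Reactants: 9 C1 ketone; 10 trimethylsulfoxonium iodide
Product: 13 (3S,4S,7S,8R)-8-(tert-butyldimethylsilyloxy)-4,7-bis(2-naphthylmethoxy)-1-oxaspiro[2.5]oct-5-ene (C1 spiro-oxirane), via dimethylsulfoxonium methylide 11 (not isolated), via C1 alkoxide betaine 12 (not isolated)
Conditions: Me3S(O)I (1.5 equiv), NaH (1.4 equiv), DMSO, rt until H2 evolution ends; then 9 in THF, 0 °C → rt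
Reagents that add atoms: trimethylsulfoxonium iodide 10, C[S+](C)(C)=O.[I-] (delivers CH2 through ylide 11, C[S+](C)(=O)[CH2-])
Why: The ylide carbon adds reversibly to the C1 carbonyl to give betaine 12, whose alkoxide then expels DMSO from C7, so that C1–C7 and C7–O are made in one operation. The closest known reaction type is the Corey–Chaykovsky epoxidation of protected inososes and other polyoxygenated cyclohexanones with dimethylsulfoxonium methylide. The oxirane closes in the 3-exo-tet mode with the alkoxide oxygen antiperiplanar to the C7–S bond. C1 is controlled by its two neighbours: in the half-chair with O2, O3 and O6 (pseudo)equatorial the reversible addition funnels through the betaine whose bulky CH2S(O)Me2 arm is equatorial, on the face opposite O2 and O6, and in the ring-flipped conformer that same face is anti to both axial alpha C–O bonds, so CH2 ends trans and the oxirane oxygen cis to O2 and O6. The step needs carbonyl addition to outrun deprotonation at the doubly activated C6–H and at C2–H; the two alpha-oxygens raise the electrophilicity of C1, the arylmethyl ethers at O3 and O6 are poor leaving groups for E1cB loss and offer the enolate no rearrangement path, and the ylide is preformed without excess NaH and used cold. C4=C5 is not conjugated with the ketone, so cyclopropanation does not compete.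

**Step 9**
Reactants: 13 C1 spiro-oxirane; 14 benzoic acid
Product: 15 [(1S,2R,3S,6S)-2-(tert-butyldimethylsilyloxy)-1-hydroxy-3,6-bis(2-naphthylmethoxy)cyclohex-4-en-1-yl]methyl benzoate
Conditions: PhCO2H (3 equiv), Cs2CO3 (0.5 equiv), DMF, 80 °C
Reagents that add atoms: benzoic acid 14, OC(=O)c1ccccc1
Why: SN2 opening of the 2,2-disubstituted oxirane by caesium benzoate at its unsubstituted carbon C7, whose rear side points away from the ring, leaves the C1–O bond and the C1 configuration untouched, while the excess acid protonates the tertiary alkoxide before acyl or silyl transfer can start.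

**Step 10**
Reactants: 15 hydroxy benzoate
Product: 16 [(1S,2R,3S,6S)-2-(tert-butyldimethylsilyloxy)-1,3,6-trihydroxycyclohex-4-en-1-yl]methyl benzoate
Conditions: DDQ (2.5 equiv), CH2Cl2/pH 7 phosphate buffer (10:1), 0 °C → rt
Reagents that add atoms: none
Why: Oxidative cleavage of the 2-naphthylmethyl ethers with DDQ (hydride abstraction, then hydrolysis of the oxocarbenium ions) should free O3 and O6 without touching the silyl ether, the benzoate or the alkene.

**Step 11**
Reactants: 16 triol
Product: 17 1,6-O-isopropylidene derivative of 16 (1S,2R,3S,6S; cis-fused dioxolane on C1/C6, O3–H free)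
Conditions: 2,2-dimethoxypropane, PPTS (10 mol %), acetone, 40 °C
Reagents that add atoms: 2,2-dimethoxypropane, COC(C)(C)OC
Why: In this acid-catalysed transketalisation O1 and O6 are the only free cis-vicinal pair (O2 is silylated, O3 is trans-1,3 to O1), so the dioxolane can form only there.

**Step 12**
Reactants: 17 acetonide silyl ether
Product: 18 1,6-O-isopropylidene 2,3-diol (1R,2R,3S,6S; descriptor at C1 changes by priority only)
Conditions: Bu4NF/AcOH (1:1), THF, rt
Reagents that add atoms: none
Why: Fluoride-induced desilylation, buffered with acetic acid so that no alkoxide lives long enough to trigger migration of the C7 benzoate, frees O2.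

**Step 13**
Reactants: 18 2,3-diol
Product: 19 2,3-di-O-acetyl-1,6-O-isopropylidene benzoate (1S,2R,3S,6S)
Conditions: Ac2O, pyridine, DMAP (cat.), CH2Cl2, 0 °C → rt
Reagents that add atoms: acetic anhydride, CC(=O)OC(C)=O
Why: DMAP-catalysed acetylation esterifies the hydroxyls at C2 and C3, the only free ones left.

**Step 14**
Reactants: 19 diacetate acetonide
Product: 20 [(1S,2R,3S,6S)-2,3-diacetoxy-1,6-dihydroxycyclohex-4-en-1-yl]methyl benzoate (target)
Conditions: AcOH/H2O (4:1), 40 °C
Reagents that add atoms: none
Why: Mild acid-catalysed ketal hydrolysis frees the C1/C6 cis-diol, the esters tolerate aqueous acetic acid, and the primary benzoate and secondary acetates already occupy the thermodynamically preferred positions so that migration to the tertiary O1 or the hindered O6 is not expected.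

**Compound list**

1 | p-benzoquinone | O=C1C=CC(=O)C=C1 | starting material
2 | (±)-trans-5,6-dibromocyclohex-2-ene-1,4-dione (racemic, one enantiomer drawn) | O=C1C=CC(=O)[C@H](Br)[C@H]1Br | intermediate
3 | (±)-all-trans 5,6-dibromocyclohex-2-ene-1,4-diol (racemic, one enantiomer drawn) | O[C@@H]1C=C[C@@H](O)[C@H](Br)[C@H]1Br | intermediate
4 | (1R,4R,5S,6S)-5,6-dibromocyclohex-2-ene-1,4-diyl diacetate | CC(=O)O[C@@H]1C=C[C@@H](OC(C)=O)[C@H](Br)[C@H]1Br | intermediate
5 | disodium (1R,4R,5S,6S)-5,6-dibromocyclohex-2-ene-1,4-diolate (formed in the flask) | [Na+].[Na+].[O-][C@@H]1C=C[C@@H]([O-])[C@H](Br)[C@H]1Br | intermediate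
6 | (1R,2R,4R,7R)-3,8-dioxatricyclo[5.1.0.0(2,4)]oct-5-ene, anti-benzene dioxide | O1[C@@H]2C=C[C@H]3O[C@H]3[C@H]12 | intermediate
7 | (1S,2S,3S,6S)-3,6-bis(2-naphthylmethoxy)cyclohex-4-ene-1,2-diol | O(Cc1ccc2ccccc2c1)[C@H]3C=C[C@H](OCc1ccc2ccccc2c1)[C@@H](O)[C@@H]3O | intermediate
8 | (1R,2S,3S,6S)-2-(tert-butyldimethylsilyloxy)-3,6-bis(2-naphthylmethoxy)cyclohex-4-en-1-ol | O(Cc1ccc2ccccc2c1)[C@H]3C=C[C@H](OCc1ccc2ccccc2c1)[C@@H](O)[C@@H]3O[Si](C)(C)C(C)(C)C | intermediate
9 | (2R,3S,6S)-2-(tert-butyldimethylsilyloxy)-3,6-bis(2-naphthylmethoxy)cyclohex-4-en-1-one | O(Cc1ccc2ccccc2c1)[C@H]3C=C[C@H](OCc1ccc2ccccc2c1)C(=O)[C@@H]3O[Si](C)(C)C(C)(C)C | intermediate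
10 | trimethylsulfoxonium iodide | C[S+](C)(C)=O.[I-] | starting material
11 | dimethylsulfoxonium methylide (formed in the flask) | C[S+](C)(=O)[CH2-] | intermediate
12 | C1 alkoxide betaine, CH2S(O)Me2 arm on the top face (formed in the flask) | O(Cc1ccc2ccccc2c1)[C@H]3C=C[C@H](OCc1ccc2ccccc2c1)[C@@]([O-])(C[S+](C)(C)=O)[C@@H]3O[Si](C)(C)C(C)(C)C | intermediate
13 | (3S,4S,7S,8R)-8-(tert-butyldimethylsilyloxy)-4,7-bis(2-naphthylmethoxy)-1-oxaspiro[2.5]oct-5-ene | O(Cc1ccc2ccccc2c1)[C@H]3C=C[C@H](OCc1ccc2ccccc2c1)[C@@]4(CO4)[C@@H]3O[Si](C)(C)C(C)(C)C | intermediate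
14 | benzoic acid | OC(=O)c1ccccc1 | starting material
15 | [(1S,2R,3S,6S)-2-(tert-butyldimethylsilyloxy)-1-hydroxy-3,6-bis(2-naphthylmethoxy)cyclohex-4-en-1-yl]methyl benzoate | O(Cc1ccc2ccccc2c1)[C@H]3C=C[C@H](OCc1ccc2ccccc2c1)[C@@](O)(COC(=O)c1ccccc1)[C@@H]3O[Si](C)(C)C(C)(C)C | intermediate
16 | [(1S,2R,3S,6S)-2-(tert-butyldimethylsilyloxy)-1,3,6-trihydroxycyclohex-4-en-1-yl]methyl benzoate | O[C@H]1C=C[C@H](O)[C@@](O)(COC(=O)c2ccccc2)[C@@H]1O[Si](C)(C)C(C)(C)C | intermediate
17 | 1,6-O-isopropylidene-2-O-TBS 3-ol benzoate | O[C@H]1C=C[C@@H]2OC(C)(C)O[C@]2(COC(=O)c3ccccc3)[C@@H]1O[Si](C)(C)C(C)(C)C | intermediate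
18 | 1,6-O-isopropylidene 2,3-diol benzoate | O[C@H]1C=C[C@@H]2OC(C)(C)O[C@]2(COC(=O)c3ccccc3)[C@@H]1O | intermediate
19 | 2,3-di-O-acetyl-1,6-O-isopropylidene benzoate | CC(=O)O[C@H]1C=C[C@@H]2OC(C)(C)O[C@]2(COC(=O)c3ccccc3)[C@@H]1OC(C)=O | intermediate
20 | [(1S,2R,3S,6S)-2,3-diacetoxy-1,6-dihydroxycyclohex-4-en-1-yl]methyl benzoate | CC(=O)O[C@H]1C=C[C@H](O)[C@@](O)(COC(=O)c2ccccc2)[C@@H]1OC(C)=O | target

Total step count: 14. Longest linear sequence: 14 steps, from p-benzoquinone.

**Steps most likely to fail**

Step 8. The ylide may act as a base. Deprotonation at C6–H (allylic and alpha to the ketone) or at C2–H could be followed by loss of the C3 alkoxide and aromatisation, or by C6 epimerisation. An oxygen-to-oxygen silyl shift in the betaine and a share of attack from the bottom face could also erode the result. The fallback sets out from 9 and makes the same C1–C7 bond with a bulky, barely basic hydroxymethyl anion equivalent. (Isopropoxydimethylsilyl)methylmagnesium chloride with CeCl3 in THF at −78 °C should add equatorially, anti to O2 and O6, to give the beta-hydroxysilane F1. Tamao–Fleming oxidation (H2O2, KF, KHCO3, THF/MeOH, rt), which a secondary TBS ether should survive, gives the C1,C7-diol F2. Selective benzoylation of the primary hydroxyl (BzCl, pyridine, CH2Cl2, −20 °C) comes back to the route at 15.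

Step 5. Control over the double opening may be lost in several ways: SN2′ attack at the alkene carbons, ionisation to an allyl cation with partial cis opening, Lewis-acid isomerisation of the bis-oxirane towards phenolic material, and oligomerisation through the liberated hydroxyls. The fallback sets out from 6, makes the solvent the nucleophile, and puts the ethers on afterwards under tin control. Heating in water at 60 °C without Lewis acid should give the crystalline all-trans tetrol F3, freed from isomers by recrystallisation. Bu2SnO (2 equiv, MeOH reflux, then toluene) gives the bis(dibutylstannylene) acetal F4 spanning O1/O6 and O2/O3. 2-(Bromomethyl)naphthalene with Bu4NBr (cat.) in toluene at 100 °C should alkylate the less hindered allylic oxygen of each tin acetal and come back to the route at 7.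

Step 10. The C6 oxocarbenium ion may be captured by the neighbouring C1 hydroxyl (oxidative acetalisation) instead of by water, and the liberated allylic alcohols may be over-oxidised during the slower cleavage of the second ether. The fallback sets out from 15 and makes this capture the intended reaction. DDQ (2.5 equiv) with 4 Å molecular sieves in dry CH2Cl2, followed by aqueous NaHCO3, should tie O6 and O1 into a 2-naphthylmethylidene acetal while the O3 ether is lost on work-up, giving the acetal alcohol F5. This acetal takes over the role of the isopropylidene ketal. Bu4NF/AcOH gives the 2,3-diol F6, Ac2O/pyridine/DMAP gives the diacetate F7, and AcOH/H2O at 40 °C removes the acetal and comes back to the route at target 20.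

**Further compounds**

F1 | step 8 | C1 tertiary alcohol bearing CH2SiMe2(OiPr) on the top face, otherwise as 15 | O(Cc1ccc2ccccc2c1)[C@H]3C=C[C@H](OCc1ccc2ccccc2c1)[C@@](O)(C[Si](C)(C)OC(C)C)[C@@H]3O[Si](C)(C)C(C)(C)C
F2 | step 8 | C1,C7-diol (debenzoyl 15) | O(Cc1ccc2ccccc2c1)[C@H]3C=C[C@H](OCc1ccc2ccccc2c1)[C@@](O)(CO)[C@@H]3O[Si](C)(C)C(C)(C)C
F3 | step 5 | (1S,2R,3R,4S)-cyclohex-5-ene-1,2,3,4-tetrol (all-trans) | O[C@H]1C=C[C@H](O)[C@@H](O)[C@@H]1O
F4 | step 5 | bis(dibutylstannylene) acetal of F3 across O1/O6 and O2/O3 | CCCC[Sn]1(CCCC)O[C@H]2C=C[C@@H]3O[Sn](CCCC)(CCCC)O[C@H]3[C@@H]2O1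
F5 | step 10 | 1,6-O-(2-naphthylmethylidene)-2-O-TBS 3-ol benzoate (epimers at the acetal carbon) | O[C@H]1C=C[C@@H]2OC(c3ccc4ccccc4c3)O[C@]2(COC(=O)c3ccccc3)[C@@H]1O[Si](C)(C)C(C)(C)C
F6 | step 10 | 1,6-O-(2-naphthylmethylidene) 2,3-diol benzoate | O[C@H]1C=C[C@@H]2OC(c3ccc4ccccc4c3)O[C@]2(COC(=O)c3ccccc3)[C@@H]1O
F7 | step 10 | 2,3-di-O-acetyl-1,6-O-(2-naphthylmethylidene) benzoate | CC(=O)O[C@H]1C=C[C@@H]2OC(c3ccc4ccccc4c3)O[C@]2(COC(=O)c3ccccc3)[C@@H]1OC(C)=O
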